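## Retrosynthetic overview

- The route rests on one feature of the 2,3-dihydro-4H-pyran-4-one ring: O1 is the enol oxygen of a 1,3-dicarbonyl spanning C4 and C6, and C2 lies β to the C4 ketone. O1–C2 is therefore an oxa-Michael bond. Cutting it opens the only ring, erases the only stereocentre and gives the achiral dienedione 7.
- 7 is cut into the E-enone 5 and an acetyl unit (crossed Claisen acylation at the methyl ketone).
- 5 is cut into aldehyde 3 and phosphonate 4 (Horner–Wadsworth–Emmons, which fixes the E geometry).
- 3 comes from nervonic acid 1 by reduction and reoxidation; the acid supplies the complete C23 side chain with its Z-alkene.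
- Ring order: the single ring is formed last, in step 5, and C2 is set in the same event.

Key step: step 5

Assumption: the facial sense of a cinchona squaramide on this substrate class cannot be read from precedent; the quinine-derived catalyst is written, and its quinidine-derived pseudoenantiomer is substituted if the first analytical run shows closure on the Si face of C6 of 7.

## Route

Step 1
Reactants: 1 nervonic acid [(Z)-tetracos-15-enoic acid]
Product: 2 (Z)-tetracos-15-en-1-ol
Conditions: LiAlH4, THF, 0 °C → reflux; H2O/aq. NaOH work-up
Reagents that add atoms: none
Why: Hydride reduction of the carboxylic acid to the primary alcohol; the isolated, unactivated Z-alkene is inert to aluminium hydride.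

Step 2
Reactants: 2 (Z)-tetracos-15-en-1-ol
Product: 3 (Z)-tetracos-15-enal
Conditions: TEMPO (10 mol %), PhI(OAc)2 (1.1 equiv), CH2Cl2, rt
Reagents that add atoms: none
Why: Oxoammonium-mediated oxidation of a primary alcohol stops at the aldehyde in anhydrous CH2Cl2 and leaves the isolated Z-alkene alone; the aldehyde is used at once.

Step 3
Reactants: 3 (Z)-tetracos-15-enal; 4 diethyl (2-oxopropyl)phosphonate
Product: 5 (3E,18Z)-heptacosa-3,18-dien-2-one
Conditions: 4 (1.2 equiv), NaH (1.15 equiv), THF, 0 °C; then 3, 0 °C → rt
Reagents that add atoms: none
Why: Horner–Wadsworth–Emmons olefination; the stabilised β-ketophosphonate anion adds reversibly and collapses through the more stable oxaphosphetane, which should give the E-enone almost exclusively, and it is too weakly basic to enolise the aldehyde to a significant extent.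

Step 4
Reactants: 5 (3E,18Z)-heptacosa-3,18-dien-2-one
Product: 7 (5E,20Z)-nonacosa-5,20-diene-2,4-dione, via lithium cross-conjugated dienolate 6 (not isolated)
Conditions: LiHMDS (2.2 equiv), THF, −78 °C, slow addition of 5; MeC(O)N(OMe)Me (1.3 equiv), −78 → 0 °C; cold 1 M HCl quench
Reagents that add atoms: N-methoxy-N-methylacetamide, CC(=O)N(C)OC
Why: Slow addition of 5 to excess amide base at −78 °C removes the kinetically favoured α′-methyl proton and keeps free enone away from its own enolate, and the dienolate then undergoes a crossed Claisen-type C-acylation in which the second equivalent of base takes up the acidic proton of the new 1,3-diketone, so that no enolate is lost to proton transfer; the cold acidic quench returns neutral, enolised 7 before it can cyclise.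

Step 5
Reactants: 7 (5E,20Z)-nonacosa-5,20-diene-2,4-dione
Product: 8 (2R)-6-methyl-2-[(14Z)-tricos-14-en-1-yl]-2,3-dihydro-4H-pyran-4-one
Conditions: quinine-derived squaramide [3-{[3,5-bis(trifluoromethyl)phenyl]amino}-4-{[(8α,9S)-6′-methoxycinchonan-9-yl]amino}cyclobut-3-ene-1,2-dione] (10 mol %), PhMe/CH2Cl2, 0.05 M, −20 °C; AcOH quench, filtration through SiO2
Reagents that add atoms: none
Why: Proposed new method: the quinuclidine nitrogen takes the acidic proton of the enolised 1,3-diketone (the diketo form and both enols of 7 give the same diketonate), the squaramide N–H bonds hold the oxygen on C4, and the oxygen on C2 adds to the enone β-carbon C6 (numbering of 7) as charge flows onto the bound C4 oxygen, after which the ammonium protonates C5 and releases 8 and the catalyst. The closest known reaction type is the amine–thiourea or amine–squaramide-catalysed oxa-Michael closure of 2′-hydroxychalcones to flavanones, together with the racemic acid- or base-mediated closure of 5-ene-1,3-diones to 2,3-dihydro-4H-pyran-4-ones; what is new is an acyclic aliphatic diketonate as the oxygen nucleophile under enantiocontrol. The dihydropyranone ring closes in a 6-endo-trig mode through a twisted transition state in which the C2=C3 enolate unit turns out of the enone plane so that oxygen meets C6 from above. The new stereocentre (ring C2) is set by the catalyst pocket, which must deliver oxygen to the Re face of C6 of the E-enone to give the R configuration. The step needs enantiofacial selectivity and oxygen rather than carbon attack: the single E geometry from step 3 and the converging tautomers present one substrate to the catalyst, the central carbon C3 cannot reach C6 within the molecule, dilution holds back intermolecular C-Michael addition, and the remote Z-alkene is inert. Because the product can reopen by E1cB loss of the ring oxygen under the same amine, the run is kept cold, stopped at high conversion and quenched with acetic acid before chromatography.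

## Compound list

1 | nervonic acid, (Z)-tetracos-15-enoic acid | CCCCCCCC/C=C\CCCCCCCCCCCCCC(=O)O | starting material
2 | (Z)-tetracos-15-en-1-ol | CCCCCCCC/C=C\CCCCCCCCCCCCCCO | intermediate
3 | (Z)-tetracos-15-enal | CCCCCCCC/C=C\CCCCCCCCCCCCCC=O | intermediate
4 | diethyl (2-oxopropyl)phosphonate | CCOP(=O)(CC(C)=O)OCC | starting material
5 | (3E,18Z)-heptacosa-3,18-dien-2-one | CCCCCCCC/C=C\CCCCCCCCCCCCC/C=C/C(C)=O | intermediate
6 | lithium (3E,18Z)-heptacosa-1,3,18-trien-2-olate (cross-conjugated dienolate, not isolated) | CCCCCCCC/C=C\CCCCCCCCCCCCC/C=C/C(=C)O[Li] | intermediate
7 | (5E,20Z)-nonacosa-5,20-diene-2,4-dione (drawn as the diketo tautomer; mainly enolised) | CCCCCCCC/C=C\CCCCCCCCCCCCC/C=C/C(=O)CC(C)=O | intermediate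
8 | (2R)-6-methyl-2-[(14Z)-tricos-14-en-1-yl]-2,3-dihydro-4H-pyran-4-one | CCCCCCCC/C=C\CCCCCCCCCCCCC[C@@H]1CC(=O)C=C(C)O1 | target

## Step count and risks

Total step count: 5. Longest linear sequence: 5.

**Step 5 (bears the label).** The diketonate is a weak, strongly delocalised oxygen nucleophile and may close slowly. Intermolecular C-Michael oligomerisation, an uncatalysed racemic closure, or reversible ring opening of the product under the amine could then erode conversion and enantiomeric purity.

The fallback uses known chemistry, sets out from aldehyde 3 and returns to the route at 8. Commercial 4-(trimethylsilyloxy)pent-3-en-2-one is deprotonated with LDA and silylated with TMSCl (THF, −78 °C) to give 2,4-bis(trimethylsilyloxy)penta-1,3-diene F1. A Ti(OiPr)4/(S)-BINOL-catalysed vinylogous Mukaiyama aldol addition of the terminal carbon of F1 to 3 (THF, −78 °C → rt), with acidic desilylation on work-up, should give (6R,20Z)-6-hydroxynonacos-20-ene-2,4-dione F2. The BINOL hand is chosen from the usual facial sense of Ti/BINOL carbonyl additions; the configuration of F2 is to be confirmed by MTPA ester analysis, and (R)-BINOL is used instead if needed. Acid-catalysed cyclodehydration of F2 (TFA, CH2Cl2, 0 °C) closes the ring at the methyl-bearing carbonyl by hemiketal formation and loss of water. The carbinol C–O bond and its configuration are untouched, and the product is 8.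

**Step 4.** Acyl transfer from the N-methoxy-N-methylamide may be sluggish. The dienolate could then equilibrate (γ-deprotonation, self-Michael addition to regenerated enone), or proton transfer from the product could stall conversion.

The fallback sets out from 5 and returns at 7. The dienolate 6, generated with LDA (1.05 equiv, THF, −78 °C), is trapped with acetaldehyde and quenched cold with acetic acid to give racemic (5E,20Z)-2-hydroxynonacosa-5,20-dien-4-one F3. Oxidation of this β-hydroxy ketone with IBX (EtOAc, 70 °C) or Dess–Martin periodinane (NaHCO3, CH2Cl2, 0 °C) gives 7. The carbinol stereocentre of F3 is destroyed, so its configuration is immaterial.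

**Step 3.** The basic phosphonate anion may partly enolise the aldehyde and cause self-aldol condensation, or E selectivity may be incomplete. A Z-enone carried into the key step would degrade its facial control.

The fallback sets out from 3 and returns at 5. Aldol addition of the lithium enolate of acetone (LDA, acetone in excess, THF, −78 °C) to 3 gives racemic (18Z)-4-hydroxyheptacos-18-en-2-one F4. Mesylation (MsCl, Et3N, CH2Cl2, 0 °C) gives (18Z)-2-oxoheptacos-18-en-4-yl methanesulfonate F5. F5 eliminates in the same flask (DBU, rt) by an E1cB pathway to the thermodynamically favoured E-enone 5.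

## Further compounds

F1 | step 5 | 2,4-bis(trimethylsilyloxy)penta-1,3-diene | C=C(O[Si](C)(C)C)C=C(C)O[Si](C)(C)C
F2 | step 5 | (6R,20Z)-6-hydroxynonacos-20-ene-2,4-dione | CCCCCCCC/C=C\CCCCCCCCCCCCC[C@@H](O)CC(=O)CC(C)=O
F3 | step 4 | (5E,20Z)-2-hydroxynonacosa-5,20-dien-4-one (racemic) | CCCCCCCC/C=C\CCCCCCCCCCCCC/C=C/C(=O)CC(C)O
F4 | step 3 | (18Z)-4-hydroxyheptacos-18-en-2-one (racemic) | CCCCCCCC/C=C\CCCCCCCCCCCCCC(O)CC(C)=O
F5 | step 3 | (18Z)-2-oxoheptacos-18-en-4-yl methanesulfonate (racemic) | CCCCCCCC/C=C\CCCCCCCCCCCCCC(OS(C)(=O)=O)CC(C)=O
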